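**Plan**

Numbering: tetralone C1 (C=O) to C4 (stereocentre), C4a–C8a; naphthyl C1′ (bonded to C4), C4′ (OH), C8′ (OMe).
Cut 1 (last ring): C1′–C8a′ and C4′–C4a′. Ring A of the naphthol (C1′–C4′ plus the oxygen on C4′) is a 2-substituted furan and the methoxy ring is 3-methoxybenzyne. The para pair C1′-alkyl/C4′-OH and the peri C8′-OMe are what a (4+2) cycloaddition followed by acid opening of the oxygen bridge leaves behind.
Cut 2: C4–C1′, made earlier as the bond from C4 to C2 of furan by nickel-catalysed coupling of a 4-bromotetralone with 2-furylzinc chloride, a small nucleophile in place of a peri-hindered naphthyl one.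
Forward order: the tetralone is bought; its methyl ethers are exchanged for pivalates, C4 is brominated and the furan joined; ring A is then closed on the furan as a 1,4-epoxide, aromatised to the naphthol, and the pivalates are removed.
Stereochemistry: the only stereocentre, C4, is set by catalyst control in the enantioconvergent coupling. It is R in the furyl compound and S in the target only because the CIP rank of the aryl group changes; the bridgehead centres of the cycloadduct are transient.

Key step: step 5

Assumption: the bis(oxazoline) antipode that delivers the (R)-furyl tetralone is the one used; the ligand is 2,2′-(propane-2,2-diyl)bis(4-phenyl-4,5-dihydrooxazole).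

**Route**

Step 1
Reactants: 1 5,8-dimethoxy-3,4-dihydronaphthalen-1(2H)-one
Product: 2 5,8-dihydroxy-3,4-dihydronaphthalen-1(2H)-one
Conditions: BBr3 (3 equiv), CH2Cl2, −78 °C → rt; then H2O
Reagents that add atoms: none
Why: Lewis-acid ether cleavage, in which BBr3 coordinates each aryl methyl ether and bromide removes the methyl group by SN2 attack while the ketone is inert; the methyl ethers are removed now because they could not later be distinguished from the C8′ methoxy group.

Step 2
Reactants: 2 5,8-dihydroxy-3,4-dihydronaphthalen-1(2H)-one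
Product: 3 5,8-bis(pivaloyloxy)-3,4-dihydronaphthalen-1(2H)-one
Conditions: PivCl (2.5 equiv), Et3N, DMAP (cat.), CH2Cl2, 0 °C → rt
Reagents that add atoms: pivaloyl chloride, CC(C)(C)C(Cl)=O
Why: DMAP-catalysed acylation of both phenols, including the hydrogen-bonded C8 hydroxyl, gives esters that resist fluoride, deactivate the ring toward electrophilic bromination in step 3 and keep the phenols from being arylated in step 5.

Step 3
Reactants: 3 5,8-bis(pivaloyloxy)-3,4-dihydronaphthalen-1(2H)-one
Product: 4 racemic 4-bromo-5,8-bis(pivaloyloxy)-3,4-dihydronaphthalen-1(2H)-one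
Conditions: NBS (1.05 equiv), AIBN (cat.), PhCF3, 80 °C, argon; used crude
Reagents that add atoms: N-bromosuccinimide, O=C1CCC(=O)N1Br
Why: Wohl–Ziegler bromination, in which a bromine atom abstracts hydrogen from C4, the only benzylic CH2 group, as in the known conversion of 1-tetralone into 4-bromo-1-tetralone; the acyloxy groups suppress ring bromination, and the bromide is not purified because it loses HBr easily.

Step 4
Reactants: 4 racemic 4-bromo-5,8-bis(pivaloyloxy)-3,4-dihydronaphthalen-1(2H)-one, 5 furan
Product: 8 (R)-4-(furan-2-yl)-5,8-bis(pivaloyloxy)-3,4-dihydronaphthalen-1(2H)-one, via 2-furyllithium 6 (not isolated), via 2-furylzinc chloride 7 (not isolated)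
Conditions: 5 (1.6 equiv), n-BuLi, THF, 0 °C; ZnCl2, 0 °C → rt; then 4, NiBr2·glyme (10 mol%), bis(oxazoline) (13 mol%) of the handedness that delivers (R)-8, CH2Cl2–THF, −40 °C
Reagents that add atoms: none
Why: Enantioconvergent Negishi cross-coupling of a racemic secondary benzylic bromide, in which the nickel/bis(oxazoline) catalyst turns both enantiomers of 4 into the same planar benzylic radical and the chiral furyl–nickel complex sets the C4 configuration in the C–C bond-forming step (catalyst control).

Step 5
Reactants: 8 (R)-4-(furan-2-yl)-5,8-bis(pivaloyloxy)-3,4-dihydronaphthalen-1(2H)-one, 9 3-methoxy-2-(trimethylsilyl)phenyl trifluoromethanesulfonate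
Product: 11 (4R)-4-(8-methoxy-1,4-dihydro-1,4-epoxynaphthalen-1-yl)-5,8-bis(pivaloyloxy)-3,4-dihydronaphthalen-1(2H)-one as a mixture of the two bridgehead diastereomers, via 3-methoxybenzyne 10 (not isolated)
Conditions: CsF (4 equiv), MeCN, rt; 9 (2 equiv) added slowly
Reagents that add atoms: none
Why: Fluoride removes the trimethylsilyl group of 9 and the aryl anion expels triflate, releasing 3-methoxybenzyne 10, which adds across C2 and C5 of the furan of 8 in a concerted but asynchronous (4+2) cycloaddition; this is the aryne–furan Diels–Alder reaction, the standard route to 1,4-epoxy-1,4-dihydronaphthalenes. The six-membered carbocycle that becomes ring A closes in this intermolecular cycloaddition by formation of C1′–C8a′ and C4′–C4a′, the furan oxygen remaining as the 1,4-bridge. The two bridgehead stereocentres arise without useful control from the distant C4 centre, which does not matter because both diastereomers lose these centres on aromatisation in step 6; C4 itself is a spectator and keeps its configuration. The selectivity the step needs is regiochemical: the inductively withdrawing methoxy group distorts the aryne so that the carbon remote from oxygen is the electrophilic terminus, and the more nucleophilic unsubstituted furan carbon C5 should bond there, which places the tetralone-bearing carbon next to the methoxy-bearing ring carbon as the peri C1′/C8′ relationship requires. The bulk of the tetralone opposes this orientation, so the regioisomeric adduct is expected as a by-product and would be removed by chromatography here or, more easily, after step 6, where only the unwanted isomer has an internally hydrogen-bonded peri hydroxy–methoxy pair. The phenols are carried as pivalates because free phenoxides would be arylated by the aryne, and 9 is used in excess because 8 is the valuable partner.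

Step 6
Reactants: 11 (4R)-4-(8-methoxy-1,4-dihydro-1,4-epoxynaphthalen-1-yl)-5,8-bis(pivaloyloxy)-3,4-dihydronaphthalen-1(2H)-one
Product: 12 (S)-4-(4-hydroxy-8-methoxynaphthalen-1-yl)-5,8-bis(pivaloyloxy)-3,4-dihydronaphthalen-1(2H)-one
Conditions: CF3CO2H, CH2Cl2, 0 °C → rt
Reagents that add atoms: none
Why: Acid-catalysed isomerisation of a 1,4-epoxy-1,4-dihydronaphthalene to a 1-naphthol, in which the protonated bridge ionises at the tertiary C1′ (a benzylic, allylic cation stabilised by the ortho methoxy group), the oxygen stays on C4′ and loss of the C4′ hydrogen (directly or after a 1,2-hydride shift and enolisation) aromatises ring A, so that both bridgehead diastereomers give one naphthol without touching C4.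

Step 7
Reactants: 12 (S)-4-(4-hydroxy-8-methoxynaphthalen-1-yl)-5,8-bis(pivaloyloxy)-3,4-dihydronaphthalen-1(2H)-one
Product: 13 (S)-5,8-dihydroxy-4-(4-hydroxy-8-methoxynaphthalen-1-yl)-3,4-dihydronaphthalen-1(2H)-one
Conditions: K2CO3 (excess), degassed MeOH, 40 °C, argon; then aq. HCl
Reagents that add atoms: none
Why: Base-mediated methanolysis (transesterification) of the two aryl pivalates, which are activated phenyl esters, leaves the aryl methyl ether, the ketone and the C4 stereocentre (not alpha to the carbonyl) untouched; oxygen is excluded because the hydroquinone anion is easily oxidised.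

**Compound list**

1 | 5,8-dimethoxy-3,4-dihydronaphthalen-1(2H)-one | COc1ccc(OC)c2C(=O)CCCc12 | starting material
2 | 5,8-dihydroxy-3,4-dihydronaphthalen-1(2H)-one | Oc1ccc(O)c2C(=O)CCCc12 | intermediate
3 | 5,8-bis(pivaloyloxy)-3,4-dihydronaphthalen-1(2H)-one | CC(C)(C)C(=O)Oc1ccc(OC(=O)C(C)(C)C)c2C(=O)CCCc12 | intermediate
4 | racemic 4-bromo-5,8-bis(pivaloyloxy)-3,4-dihydronaphthalen-1(2H)-one | CC(C)(C)C(=O)Oc1ccc(OC(=O)C(C)(C)C)c2C(=O)CCC(Br)c12 | intermediate
5 | furan | c1ccoc1 | starting material
6 | 2-furyllithium | [Li]c1ccco1 | intermediate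
7 | 2-furylzinc chloride | Cl[Zn]c1ccco1 | intermediate
8 | (R)-4-(furan-2-yl)-5,8-bis(pivaloyloxy)-3,4-dihydronaphthalen-1(2H)-one | o1cccc1[C@@H]2CCC(=O)c3c(OC(=O)C(C)(C)C)ccc(OC(=O)C(C)(C)C)c23 | intermediate
9 | 3-methoxy-2-(trimethylsilyl)phenyl trifluoromethanesulfonate | COc1cccc(OS(=O)(=O)C(F)(F)F)c1[Si](C)(C)C | starting material
10 | 3-methoxybenzyne (1,2-didehydro-3-methoxybenzene) | COC1=CC=CC#C1 | intermediate
11 | (4R)-4-(8-methoxy-1,4-dihydro-1,4-epoxynaphthalen-1-yl)-5,8-bis(pivaloyloxy)-3,4-dihydronaphthalen-1(2H)-one, both bridgehead diastereomers (bridgeheads left unspecified) | COc1cccc2C3OC(C=C3)(c12)[C@@H]1CCC(=O)c2c(OC(=O)C(C)(C)C)ccc(OC(=O)C(C)(C)C)c12 | intermediate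
12 | (S)-4-(4-hydroxy-8-methoxynaphthalen-1-yl)-5,8-bis(pivaloyloxy)-3,4-dihydronaphthalen-1(2H)-one | COc1cccc2c(O)ccc([C@@H]3CCC(=O)c4c(OC(=O)C(C)(C)C)ccc(OC(=O)C(C)(C)C)c43)c12 | intermediate
13 | (S)-5,8-dihydroxy-4-(4-hydroxy-8-methoxynaphthalen-1-yl)-3,4-dihydronaphthalen-1(2H)-one | COc1cccc2c(O)ccc([C@@H]3CCC(=O)c4c(O)ccc(O)c43)c12 | target

**Count and risks**

Total steps: 7. Longest linear sequence: 7 steps (1 → 13).

Steps most likely to fail, most serious first:

Step 5. Steric repulsion between the tetralone and the methoxy group may override the electronic bias of the aryne. C2 of the furan would then bond to the aryne carbon remote from oxygen, and the methoxy group would end up peri to the hydroxyl instead of peri to C1′. The fallback sets out from 8 and comes back at 12; it gives the aryne a removable blocking group on its other flank.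
- Commercial 3-methoxyphenol would be acylated with diethylcarbamoyl chloride (K2CO3, MeCN, reflux) to 3-methoxyphenyl diethylcarbamate F1.
- Directed ortho-metalation between the two oxygens (s-BuLi, TMEDA, THF, −78 °C; Me3SiCl) would give 3-methoxy-2-(trimethylsilyl)phenyl diethylcarbamate F2.
- A second metalation at the remaining position ortho to the carbamate (s-BuLi, TMEDA, −78 °C; Et3SiCl) would give 3-methoxy-6-(triethylsilyl)-2-(trimethylsilyl)phenyl diethylcarbamate F3.
- LiAlH4 in THF would cleave the carbamate to 3-methoxy-6-(triethylsilyl)-2-(trimethylsilyl)phenol F4, and n-BuLi followed by Tf2O would give 3-methoxy-6-(triethylsilyl)-2-(trimethylsilyl)phenyl trifluoromethanesulfonate F5.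
- With CsF in MeCN, fluoride should attack the trimethylsilyl group in preference to the bulkier triethylsilyl group and release 3-methoxy-6-(triethylsilyl)benzyne F6. In this aryne the silyl and methoxy groups both make the carbon next to silicon the electrophilic one, and the silyl group blocks that flank. 3-Silylarynes are known to add 2-substituted furans with the furan substituent away from silicon.
- Compound 8 should therefore give the silylated cycloadduct (4R)-4-[8-methoxy-5-(triethylsilyl)-1,4-dihydro-1,4-epoxynaphthalen-1-yl]-5,8-bis(pivaloyloxy)-3,4-dihydronaphthalen-1(2H)-one F7.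
- CF3CO2H in CH2Cl2 would open the bridge to (S)-4-[4-hydroxy-8-methoxy-5-(triethylsilyl)naphthalen-1-yl]-5,8-bis(pivaloyloxy)-3,4-dihydronaphthalen-1(2H)-one F8. On warming it would remove the silyl group by protodesilylation, which is fast because ipso-protonation occurs para to the methoxy group; the product is 12.

Step 4. The chiral nickel catalyst may discriminate poorly between the faces of the hindered C4 radical, which is flanked by the peri pivalate, so that the enantiomeric purity is low. The fallback sets out from 4 and comes back at 8. Coupling of 4 with 7 under an achiral catalyst (NiCl2·glyme, 4,4′-di-tert-butyl-2,2′-bipyridine, THF–DMA, 0 °C) would give racemic 4-(furan-2-yl)-5,8-bis(pivaloyloxy)-3,4-dihydronaphthalen-1(2H)-one F9. This would be resolved by preparative chromatography on a polysaccharide-based chiral stationary phase; the R enantiomer is 8, and (S)-4-(furan-2-yl)-5,8-bis(pivaloyloxy)-3,4-dihydronaphthalen-1(2H)-one F10 is set aside.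

Step 3. Bromination may take the ionic course through the enol and go to C2 (catalysed by the HBr formed), or the C4 bromide may lose HBr and aromatise to a 1-naphthol before it can be used. The fallback sets out from 3 and comes back at 8. It replaces the free-radical chain by a copper-catalysed radical-relay chlorination of the benzylic C–H bond, which uses no free halogen and forms no hydrogen halide. CuCl with an achiral bis(oxazoline) ligand, N-fluorobenzenesulfonimide as oxidant and KCl in chlorobenzene would give racemic 4-chloro-5,8-bis(pivaloyloxy)-3,4-dihydronaphthalen-1(2H)-one F11: the sulfonimidyl radical abstracts the C4 hydrogen and divalent copper chloride transfers chlorine to the benzylic radical. The chloride is less prone to elimination than 4 and would enter the nickel coupling of step 4 in its place (with LiI added if it reacts too slowly), which gives 8.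

**Further compounds**

F1 | step 5 | 3-methoxyphenyl diethylcarbamate | CCN(CC)C(=O)Oc1cccc(OC)c1
F2 | step 5 | 3-methoxy-2-(trimethylsilyl)phenyl diethylcarbamate | CCN(CC)C(=O)Oc1cccc(OC)c1[Si](C)(C)C
F3 | step 5 | 3-methoxy-6-(triethylsilyl)-2-(trimethylsilyl)phenyl diethylcarbamate | CCN(CC)C(=O)Oc1c([Si](CC)(CC)CC)ccc(OC)c1[Si](C)(C)C
F4 | step 5 | 3-methoxy-6-(triethylsilyl)-2-(trimethylsilyl)phenol | Oc1c([Si](CC)(CC)CC)ccc(OC)c1[Si](C)(C)C
F5 | step 5 | 3-methoxy-6-(triethylsilyl)-2-(trimethylsilyl)phenyl trifluoromethanesulfonate | COc1ccc([Si](CC)(CC)CC)c(OS(=O)(=O)C(F)(F)F)c1[Si](C)(C)C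
F6 | step 5 | 3-methoxy-6-(triethylsilyl)benzyne | COC1=CC=C([Si](CC)(CC)CC)C#C1
F7 | step 5 | (4R)-4-[8-methoxy-5-(triethylsilyl)-1,4-dihydro-1,4-epoxynaphthalen-1-yl]-5,8-bis(pivaloyloxy)-3,4-dihydronaphthalen-1(2H)-one, both bridgehead diastereomers | COc1ccc([Si](CC)(CC)CC)c2C3OC(C=C3)(c12)[C@@H]1CCC(=O)c2c(OC(=O)C(C)(C)C)ccc(OC(=O)C(C)(C)C)c12
F8 | step 5 | (S)-4-[4-hydroxy-8-methoxy-5-(triethylsilyl)naphthalen-1-yl]-5,8-bis(pivaloyloxy)-3,4-dihydronaphthalen-1(2H)-one | COc1ccc([Si](CC)(CC)CC)c2c(O)ccc([C@@H]3CCC(=O)c4c(OC(=O)C(C)(C)C)ccc(OC(=O)C(C)(C)C)c43)c12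
F9 | step 4 | racemic 4-(furan-2-yl)-5,8-bis(pivaloyloxy)-3,4-dihydronaphthalen-1(2H)-one | o1cccc1C2CCC(=O)c3c(OC(=O)C(C)(C)C)ccc(OC(=O)C(C)(C)C)c23
F10 | step 4 | (S)-4-(furan-2-yl)-5,8-bis(pivaloyloxy)-3,4-dihydronaphthalen-1(2H)-one | o1cccc1[C@H]2CCC(=O)c3c(OC(=O)C(C)(C)C)ccc(OC(=O)C(C)(C)C)c23
F11 | step 3 | racemic 4-chloro-5,8-bis(pivaloyloxy)-3,4-dihydronaphthalen-1(2H)-one | CC(C)(C)C(=O)Oc1ccc(OC(=O)C(C)(C)C)c2C(=O)CCC(Cl)c12
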